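3 questions stand on this flask, and both shares need the same two amounts: what isomer of the product has grown to, and what target stands at.

| setting | north | west | north-west | flask |
|---|---|---|---|---|
| substrate | 0.092 M | 0.092 M | 0.18 M | 0.092 M |
| solid reagent | 1.3 equiv | 1.3 equiv | 1.3 equiv | 1.30 equiv |
| catalyst | 0.11 mol% | 0.17 mol% | 0.22 mol% | 0.22 mol% |
| remark | run made earlier | run made earlier | run made earlier |  |
| time |  |  |  | 5.0 d |

- north (time / d: target / %, isomer of the product / %, substrate / %): 0.250: 0.3, 3.4, 96.2; 0.417: 0, 7.0, 94.0; 0.833: 1.0, 13.8, 86.0; 1.67: 0.7, 27.5, 72.0; 3.00: 1.0, 48.2, 51.7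
- west (time / d: target / %, isomer of the product / %, substrate / %): 0.250: 0, 4.2, 96.3; 0.833: 0, 13.8, 86.2; 1.25: 0.4, 20.2, 78.6; 2.00: 0.3, 32.7, 65.9; 3.00: 0.1, 47.8, 52.0
- north-west (time / d: target / %, isomer of the product / %, substrate / %): 0.250: 0.5, 2.1, 97.8; 0.833: 0.6, 7.4, 92.3; 1.25: 0, 11.0, 88.3; 2.00: 0.3, 18.2, 81.9; 3.00: 0.5, 27.5, 72.6

(readings scatter by 0.3 percentage points)

1. share of target in target plus isomer of the product at 5.0 h
2. share of target in target plus isomer of the product at 5.0 d
3. which of target and isomer of the product there is more of at 5.0 d

- as a solid, counted per litre of solution: solid reagent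
- the numbers in the tables scatter by 0.3 percentage points (one standard deviation)
- at the start none of the solid reagent is in solution

The runs give the first amount. North and west, with 0.11 mol% and 0.17 mol% of catalyst, read 48.2 % and 47.8 % of isomer of the product at 3.00 d, while north-west, with about twice the substrate, reads 27.5 %. Per litre and averaged up to that time, west makes 0.0147 M/d and north-west 0.0165 M/d; I call the first figure the supply rate, the isomer of the product made per litre and day. Held steady, it puts the flask at 3.32 % at 5.0 h and 79.7 % at 5.0 d.

The dispute is over target. The forecast treats it as a small part of the isomer, “Overall it is about 2 % of the isomer”, and gives a share of target in the two products (the selectivity) of 4 % and 1.2 %, with isomer of the product ahead. My own reckoning differs in its numbers: I carry target into both times as a standing level, the mean of the 10 readings at 0.092 M, which is 0.380 %. That gives shares of 10.3 % and 0.475 %.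

The flask gives 10.8 % and 0.969 %, with isomer of the product ahead, 71.0 % against 0.694 % of target.

    substrate + partner ⇌ isomer of the product (K = 720 /M, k = 12.0 /M/h)
    substrate + partner ⇌ target (K = 5.40 /M, k = 27.0 /M/h)
    solid reagent ⇌ partner, rate k3*(cs3 - [partner]) while solid is left; crystals form when [partner] > cs3 (solubility = 9.70 mM, k = 0.0770 /h)
    target + catalyst ⇌ isomer of the product + catalyst, rate k4*[catalyst]*[target] forward; the back reaction follows from the equilibrium constant (k = 100 /M/h)

At 5.0 h the standing level's 10.3 % lies nearer the flask than the forecast's 4 %, but at 5.0 d the forecast's 1.2 % lies nearer than the level's 0.475 %, and target in the flask stands higher at 5.00 d, with 0.694 %, than at 0.500 d, with 0.380 %. The supply rate gave 79.7 % of isomer of the product where the flask holds 71.0 %. At 5.00 d the step between substrate + partner and target relaxes with a half-life of 0.119 h, shorter than the 0.0752 d of the step to isomer of the product.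

In the neighbour flask with 0.23 M of substrate, the supply rate gives 31.9 % of isomer of the product and, with the same level, a share of 1.18 %. The computed values there are 35.5 % and 1.08 %.

The readings were computed with made-up constants, noise included.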